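**Retrosynthetic overview**
- Last bond: the C6–O ester, by Yamaguchi acylation of the macrocyclic C6 alcohol with (S)-2-methyloxirane-2-carboxylic acid.
- Ten-membered ring (formed third): ring-closing metathesis makes the Z C4=C5 olefin between a 5-isopropenyl-3(2H)-furanone and a C6 vinyl carbinol.
- Furanone (formed second): gold-catalysed 5-endo cyclisation of an α'-hydroxy ynone, made from a C1 aldehyde and an enyne acetylide.
- Key C7–C8 bond: intermolecular Evans boron syn-aldol of a succinate-derived N-acyl oxazolidinone with the C8 aldehyde; lactonisation in the flask gives the trans γ-lactone (formed first). C6 is then set by ynone transfer hydrogenation and C13 added by Mannich/elimination.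
- C10 comes from (S)-2-methylglycidol; the side-chain acid comes from (R)-2-methylglycidol.

Assumption: both enantiomers of 2-methylglycidol, (R)-4-benzyl-1,3-oxazolidin-2-one and 2-methylbut-1-en-3-yne are taken as stock chemicals.
Numbering note: C-labels are germacrane locants (C1 furanone C=O, C2 furanone CH, C3 furanone C–O, C4=C5 ring olefin, C6 ester carbinol, C7 ring-fusion CH, C8 lactone O–CH, C9 CH2, C10 quaternary carbon, C11–C13 methylene lactone). Where an R/S label changes at a centre that is not touched (ring C4 = C7, and C6 on going from alkyne to alkene), only the CIP priorities change.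

Step 1
Reactants: 1 [(2S)-2-methyloxiran-2-yl]methanol; 2 vinylmagnesium bromide
Product: 3 (2R)-2-methylpent-4-ene-1,2-diol
Conditions: 2 (2.5 equiv), CuI (10 mol%), THF, −30 → 0 °C; aq NH4Cl
Reagents that add atoms: none
Why: Copper-catalysed Grignard epoxide opening (SN2) occurs at the unsubstituted CH2 terminus, so the quaternary stereocentre (future C10) is untouched, the first equivalent of Grignard reagent only deprotonating the hydroxyl.

Step 2
Reactants: 3 (2R)-2-methylpent-4-ene-1,2-diol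
Product: 4 (4R)-2,2,4-trimethyl-4-(prop-2-en-1-yl)-1,3-dioxolane
Conditions: 2,2-dimethoxypropane, PPTS (cat.), CH2Cl2, 25 °C
Reagents that add atoms: 2,2-dimethoxypropane COC(C)(C)OC
Why: Acid-catalysed transketalisation (acetonide formation) masks the primary/tertiary 1,2-diol that later becomes C1/C10–O.

Step 3
Reactants: 4 (4R)-2,2,4-trimethyl-4-(prop-2-en-1-yl)-1,3-dioxolane
Product: 6 2-[(4R)-2,2,4-trimethyl-1,3-dioxolan-4-yl]acetaldehyde, via secondary ozonide 5 (not isolated)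
Conditions: O3, CH2Cl2, −78 °C; then PPh3, −78 → 25 °C
Reagents that add atoms: ozone [O-][O+]=O
Why: Ozonolysis with reductive work-up cleaves the only alkene to the C8 aldehyde without touching the ketal or the stereocentre.

Step 4
Reactants: 7 (4R)-4-benzyl-1,3-oxazolidin-2-one; 8 methyl 4-chloro-4-oxobutanoate
Product: 9 methyl 4-[(4R)-4-benzyl-2-oxo-1,3-oxazolidin-3-yl]-4-oxobutanoate
Conditions: Et3N, DMAP (cat.), CH2Cl2, 0 → 25 °C
Reagents that add atoms: none
Why: DMAP-catalysed N-acylation (nucleophilic acyl substitution) takes place at the acid chloride, which is far more reactive than the methyl ester.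

Step 5
Reactants: 9 methyl 4-[(4R)-4-benzyl-2-oxo-1,3-oxazolidin-3-yl]-4-oxobutanoate; 6 2-[(4R)-2,2,4-trimethyl-1,3-dioxolan-4-yl]acetaldehyde
Product: 12 (4R)-4-benzyl-3-[(2S,3R)-5-oxo-2-{[(4R)-2,2,4-trimethyl-1,3-dioxolan-4-yl]methyl}oxolane-3-carbonyl]-1,3-oxazolidin-2-one, via Z-boron enolate 10 (not isolated), via syn-aldol adduct 11 (not isolated)
Conditions: Bu2BOTf, i-Pr2NEt, CH2Cl2, 0 °C; then 6, −78 → 25 °C; pH 7 buffer
Reagents that add atoms: none
Why: In this intermolecular Evans boron syn-aldol reaction Bu2BOTf/amine enolises only the imide to the Z-enolate, which adds through a Zimmerman–Traxler chair under control of the (R)-benzyl auxiliary to set C7 (R) and C8 (S), and the aldolate then closes onto the γ-ester to give the trans γ-lactone.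

Step 6
Reactants: 12 (4R)-4-benzyl-3-[(2S,3R)-5-oxo-2-{[(4R)-2,2,4-trimethyl-1,3-dioxolan-4-yl]methyl}oxolane-3-carbonyl]-1,3-oxazolidin-2-one
Product: 14 (2S,3R)-5-oxo-2-{[(4R)-2,2,4-trimethyl-1,3-dioxolan-4-yl]methyl}oxolane-3-carboxylic acid, via peroxy acid 13 (not isolated)
Conditions: LiOH·H2O, 30% H2O2, THF/H2O, 0 °C; aq Na2SO3; 1 M HCl to pH 3 at 0 °C
Reagents that add atoms: hydrogen peroxide OO
Why: Hydroperoxide-mediated imide cleavage attacks the exocyclic carbonyl selectively and does not epimerise C7 at 0 °C, and any lactone opened by hydroxide re-closes on acidification.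

Step 7
Reactants: 14 (2S,3R)-5-oxo-2-{[(4R)-2,2,4-trimethyl-1,3-dioxolan-4-yl]methyl}oxolane-3-carboxylic acid; 15 ethynyltrimethylsilane
Product: 17 (4R,5S)-4-[3-(trimethylsilyl)prop-2-ynoyl]-5-{[(4R)-2,2,4-trimethyl-1,3-dioxolan-4-yl]methyl}oxolan-2-one, via acid chloride 16 (not isolated)
Conditions: 1-chloro-N,N,2-trimethylprop-1-en-1-amine, CH2Cl2, 0 → 25 °C; then 15, PdCl2(PPh3)2 (2 mol%), CuI (4 mol%), Et3N, THF, 25 °C
Reagents that add atoms: none
Why: Neutral acid chloride formation followed by Pd/Cu acyl Sonogashira coupling gives the silyl ynone (C6 ketone, C5 alkyne carbon) without touching the lactone or the ketal.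

Step 8
Reactants: 17 (4R,5S)-4-[3-(trimethylsilyl)prop-2-ynoyl]-5-{[(4R)-2,2,4-trimethyl-1,3-dioxolan-4-yl]methyl}oxolan-2-one
Product: 18 (4S,5S)-4-[(1S)-1-hydroxy-3-(trimethylsilyl)prop-2-yn-1-yl]-5-{[(4R)-2,2,4-trimethyl-1,3-dioxolan-4-yl]methyl}oxolan-2-one
Conditions: Ru[(S,S)-TsDPEN](p-cymene) (2 mol%), i-PrOH, 25 °C
Reagents that add atoms: none
Why: Noyori asymmetric transfer hydrogenation of the ynone is catalyst-controlled, the (S,S)-catalyst placing the alkynyl group in the aryl-like position to give the (1S) propargylic carbinol (target C6), and the neutral medium avoids C7 epimerisation and translactonisation.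

Step 9
Reactants: 18 (4S,5S)-4-[(1S)-1-hydroxy-3-(trimethylsilyl)prop-2-yn-1-yl]-5-{[(4R)-2,2,4-trimethyl-1,3-dioxolan-4-yl]methyl}oxolan-2-one
Product: 19 (4R,5S)-4-[(1S)-1-{[tert-butyl(dimethyl)silyl]oxy}-3-(trimethylsilyl)prop-2-yn-1-yl]-5-{[(4R)-2,2,4-trimethyl-1,3-dioxolan-4-yl]methyl}oxolan-2-one
Conditions: TBSCl, imidazole, DMF, 25 °C
Reagents that add atoms: tert-butyldimethylsilyl chloride CC(C)(C)[Si](C)(C)Cl
Why: Silyl ether formation protects the C6 hydroxyl and removes the risk of its translactonisation onto C12.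

Step 10
Reactants: 19 (4R,5S)-4-[(1S)-1-{[tert-butyl(dimethyl)silyl]oxy}-3-(trimethylsilyl)prop-2-yn-1-yl]-5-{[(4R)-2,2,4-trimethyl-1,3-dioxolan-4-yl]methyl}oxolan-2-one
Product: 20 (4R,5S)-4-[(1S)-1-{[tert-butyl(dimethyl)silyl]oxy}prop-2-yn-1-yl]-5-{[(4R)-2,2,4-trimethyl-1,3-dioxolan-4-yl]methyl}oxolan-2-one
Conditions: K2CO3 (0.3 equiv), MeOH, 0 °C
Reagents that add atoms: none
Why: Base-catalysed methanolytic protodesilylation cleaves only the alkynyl C–Si bond, the O–Si ether being stable and any lactone methanolysis being reversible.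

Step 11
Reactants: 20 (4R,5S)-4-[(1S)-1-{[tert-butyl(dimethyl)silyl]oxy}prop-2-yn-1-yl]-5-{[(4R)-2,2,4-trimethyl-1,3-dioxolan-4-yl]methyl}oxolan-2-one
Product: 21 (4R,5S)-4-[(1R)-1-{[tert-butyl(dimethyl)silyl]oxy}prop-2-en-1-yl]-5-{[(4R)-2,2,4-trimethyl-1,3-dioxolan-4-yl]methyl}oxolan-2-one
Conditions: H2 (1 atm), Pd/CaCO3 poisoned with Pb(OAc)2 (Lindlar catalyst), quinoline, EtOAc, 25 °C
Reagents that add atoms: none
Why: Lindlar semihydrogenation stops at the terminal alkene, giving the C5 vinyl group needed for metathesis.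

Step 12
Reactants: 21 (4R,5S)-4-[(1R)-1-{[tert-butyl(dimethyl)silyl]oxy}prop-2-en-1-yl]-5-{[(4R)-2,2,4-trimethyl-1,3-dioxolan-4-yl]methyl}oxolan-2-one; 22 N,N-dimethylmethaniminium iodide
Product: 24 (4R,5S)-4-[(1R)-1-{[tert-butyl(dimethyl)silyl]oxy}prop-2-en-1-yl]-3-[(dimethylamino)methyl]-5-{[(4R)-2,2,4-trimethyl-1,3-dioxolan-4-yl]methyl}oxolan-2-one, via lithium enolate 23 (not isolated)
Conditions: LiN(i-Pr)2, THF, −78 °C; then 22, −78 → 25 °C
Reagents that add atoms: none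
Why: Intermolecular Mannich reaction of the lactone lithium enolate with the iminium salt installs C13 at the only acidic position, and the new α-centre is erased in the next step.

Step 13
Reactants: 24 (4R,5S)-4-[(1R)-1-{[tert-butyl(dimethyl)silyl]oxy}prop-2-en-1-yl]-3-[(dimethylamino)methyl]-5-{[(4R)-2,2,4-trimethyl-1,3-dioxolan-4-yl]methyl}oxolan-2-one
Product: 26 (4R,5S)-4-[(1R)-1-{[tert-butyl(dimethyl)silyl]oxy}prop-2-en-1-yl]-3-methylidene-5-{[(4R)-2,2,4-trimethyl-1,3-dioxolan-4-yl]methyl}oxolan-2-one, via trimethylammonium iodide 25 (not isolated)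
Conditions: MeI (excess), THF, 25 °C; then 5% aq NaHCO3, CH2Cl2, 25 °C
Reagents that add atoms: none
Why: N-Quaternisation followed by mild-base E1cB (Hofmann-type) elimination of trimethylamine unveils the α-methylene lactone.

Step 14
Reactants: 26 (4R,5S)-4-[(1R)-1-{[tert-butyl(dimethyl)silyl]oxy}prop-2-en-1-yl]-3-methylidene-5-{[(4R)-2,2,4-trimethyl-1,3-dioxolan-4-yl]methyl}oxolan-2-one
Product: 27 (4R,5S)-4-[(1R)-1-{[tert-butyl(dimethyl)silyl]oxy}prop-2-en-1-yl]-5-[(2R)-2,3-dihydroxy-2-methylpropyl]-3-methylideneoxolan-2-one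
Conditions: AcOH/H2O (4:1), 25 → 40 °C
Reagents that add atoms: none
Why: Acid-catalysed ketal hydrolysis frees the diol while the secondary silyl ether and the methylene lactone tolerate aqueous acetic acid.

Step 15
Reactants: 27 (4R,5S)-4-[(1R)-1-{[tert-butyl(dimethyl)silyl]oxy}prop-2-en-1-yl]-5-[(2R)-2,3-dihydroxy-2-methylpropyl]-3-methylideneoxolan-2-one
Product: 28 (2R)-3-[(2S,3R)-3-[(1R)-1-{[tert-butyl(dimethyl)silyl]oxy}prop-2-en-1-yl]-4-methylidene-5-oxooxolan-2-yl]-2-hydroxy-2-methylpropanal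
Conditions: Dess–Martin periodinane (1.1 equiv), CH2Cl2, 0 °C
Reagents that add atoms: none
Why: Dess–Martin oxidation can only oxidise the primary alcohol (the tertiary carbinol is inert), giving the non-enolisable C1 aldehyde.

Step 16
Reactants: 28 (2R)-3-[(2S,3R)-3-[(1R)-1-{[tert-butyl(dimethyl)silyl]oxy}prop-2-en-1-yl]-4-methylidene-5-oxooxolan-2-yl]-2-hydroxy-2-methylpropanal; 29 2-methylbut-1-en-3-yne
Product: 31 (4R,5S)-4-[(1R)-1-{[tert-butyl(dimethyl)silyl]oxy}prop-2-en-1-yl]-5-[(2R)-2,3-dihydroxy-2,6-dimethylhept-6-en-4-yn-1-yl]-3-methylideneoxolan-2-one, via lithium acetylide 30 (not isolated)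
Conditions: 29 (3 equiv), n-BuLi (2.5 equiv), THF, −78 °C; then 28, −78 °C; aq NH4Cl at −78 °C
Reagents that add atoms: none
Why: Acetylide 1,2-addition to the aldehyde at −78 °C outpaces attack on the lactone or the methylene group (one equivalent is spent on the tertiary hydroxyl), and the configuration of the new carbinol is irrelevant because it is oxidised next.

Step 17
Reactants: 31 (4R,5S)-4-[(1R)-1-{[tert-butyl(dimethyl)silyl]oxy}prop-2-en-1-yl]-5-[(2R)-2,3-dihydroxy-2,6-dimethylhept-6-en-4-yn-1-yl]-3-methylideneoxolan-2-one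
Product: 32 (4R,5S)-4-[(1R)-1-{[tert-butyl(dimethyl)silyl]oxy}prop-2-en-1-yl]-5-[(2R)-2-hydroxy-2,6-dimethyl-3-oxohept-6-en-4-yn-1-yl]-3-methylideneoxolan-2-one
Conditions: Dess–Martin periodinane, CH2Cl2, 0 → 25 °C
Reagents that add atoms: none
Why: Dess–Martin oxidation of the secondary propargylic alcohol gives the α'-hydroxy ynone and removes the C1 stereocentre.

Step 18
Reactants: 32 (4R,5S)-4-[(1R)-1-{[tert-butyl(dimethyl)silyl]oxy}prop-2-en-1-yl]-5-[(2R)-2-hydroxy-2,6-dimethyl-3-oxohept-6-en-4-yn-1-yl]-3-methylideneoxolan-2-one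
Product: 33 (4R,5S)-4-[(1R)-1-{[tert-butyl(dimethyl)silyl]oxy}prop-2-en-1-yl]-3-methylidene-5-{[(2R)-2-methyl-3-oxo-5-(prop-1-en-2-yl)-2,3-dihydrofuran-2-yl]methyl}oxolan-2-one
Conditions: Ph3PAuCl (5 mol%), AgOTf (5 mol%), toluene, 25 °C
Reagents that add atoms: none
Why: Gold-catalysed 5-endo-dig intramolecular hydroalkoxylation of the ynone by the tertiary hydroxyl gives the 3(2H)-furanone with C10 untouched.

Step 19
Reactants: 33 (4R,5S)-4-[(1R)-1-{[tert-butyl(dimethyl)silyl]oxy}prop-2-en-1-yl]-3-methylidene-5-{[(2R)-2-methyl-3-oxo-5-(prop-1-en-2-yl)-2,3-dihydrofuran-2-yl]methyl}oxolan-2-one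
Product: 34 (4Z,6R,7R,8S,10R)-6-{[tert-butyl(dimethyl)silyl]oxy}-3,10-epoxy-1-oxogermacra-2,4,11(13)-trien-12,8-olide
Conditions: second-generation Hoveyda–Grubbs catalyst (10 mol%), toluene (1 mM), 100 °C
Reagents that add atoms: none
Why: Ring-closing olefin metathesis between the vinyl and isopropenyl groups forms the trisubstituted C4=C5 bond, the bridged nine-membered oxacycle strongly favouring the Z geometry and the exo-methylene being unable to compete because it could only close a cyclobutene.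

Step 20
Reactants: 34 (4Z,6R,7R,8S,10R)-6-{[tert-butyl(dimethyl)silyl]oxy}-3,10-epoxy-1-oxogermacra-2,4,11(13)-trien-12,8-olide
Product: 35 (4Z,6R,7S,8S,10R)-6-hydroxy-3,10-epoxy-1-oxogermacra-2,4,11(13)-trien-12,8-olide
Conditions: HF·pyridine, pyridine/THF, 0 → 25 °C
Reagents that add atoms: none
Why: Fluoride-mediated desilylation under buffered, non-basic conditions frees the C6 hydroxyl without translactonisation or conjugate addition.

Step 21
Reactants: 36 [(2R)-2-methyloxiran-2-yl]methanol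
Product: 37 (2S)-2-methyloxirane-2-carboxylic acid
Conditions: RuCl3·xH2O (2 mol%), NaIO4 (4 equiv), CCl4/MeCN/H2O, 0 → 25 °C; used crude
Reagents that add atoms: water O
Why: RuO4-catalysed (Sharpless) oxidation takes the primary alcohol to the acid without touching the epoxide stereocentre, the label changing from R to S by priority only.

Step 22
Reactants: 35 (4Z,6R,7S,8S,10R)-6-hydroxy-3,10-epoxy-1-oxogermacra-2,4,11(13)-trien-12,8-olide; 37 (2S)-2-methyloxirane-2-carboxylic acid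
Product: 39 (4Z,6R,7R,8S,10R)-3,10-epoxy-1-oxo-12,8-olidogermacra-2,4,11(13)-trien-6-yl (2S)-2-methyloxirane-2-carboxylate (CNP0321429.1), via mixed anhydride 38 (not isolated)
Conditions: 37, 2,4,6-trichlorobenzoyl chloride, Et3N, THF, 0 → 25 °C; then 35, DMAP, toluene, 25 °C
Reagents that add atoms: none
Why: Yamaguchi esterification transfers the epoxy acyl group from the mixed anhydride to the C6 hydroxyl by DMAP catalysis with retention at C6 and under conditions that spare the epoxide and the methylene lactone.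

**Compound list**
1 | [(2S)-2-methyloxiran-2-yl]methanol ((S)-2-methylglycidol) | OC[C@@]1(C)CO1 | starting material
2 | vinylmagnesium bromide | C=C[Mg]Br | starting material
3 | (2R)-2-methylpent-4-ene-1,2-diol | OC[C@@](O)(C)CC=C | intermediate
4 | (4R)-2,2,4-trimethyl-4-(prop-2-en-1-yl)-1,3-dioxolane | C=CC[C@]1(C)COC(C)(C)O1 | intermediate
5 | 3-{[(4R)-2,2,4-trimethyl-1,3-dioxolan-4-yl]methyl}-1,2,4-trioxolane (secondary ozonide, both epimers at the trioxolane carbon) | O1OC(C[C@]2(C)COC(C)(C)O2)OC1 | intermediate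
6 | 2-[(4R)-2,2,4-trimethyl-1,3-dioxolan-4-yl]acetaldehyde | O=CC[C@]1(C)COC(C)(C)O1 | intermediate
7 | (4R)-4-benzyl-1,3-oxazolidin-2-one | O=C1N[C@H](Cc2ccccc2)CO1 | starting material
8 | methyl 4-chloro-4-oxobutanoate | COC(=O)CCC(Cl)=O | starting material
9 | methyl 4-[(4R)-4-benzyl-2-oxo-1,3-oxazolidin-3-yl]-4-oxobutanoate | COC(=O)CCC(=O)N1[C@H](Cc2ccccc2)COC1=O | intermediate
10 | Z-dibutylboron enolate of 9 | CCCCB(CCCC)O/C(=C\CC(=O)OC)N1[C@H](Cc2ccccc2)COC1=O | intermediate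
11 | methyl (3R,4S)-3-[(4R)-4-benzyl-2-oxo-1,3-oxazolidine-3-carbonyl]-4-hydroxy-5-[(4R)-2,2,4-trimethyl-1,3-dioxolan-4-yl]pentanoate (present as its boron aldolate) | COC(=O)C[C@@H](C(=O)N1[C@H](Cc2ccccc2)COC1=O)[C@@H](O)C[C@]3(C)COC(C)(C)O3 | intermediate
12 | (4R)-4-benzyl-3-[(2S,3R)-5-oxo-2-{[(4R)-2,2,4-trimethyl-1,3-dioxolan-4-yl]methyl}oxolane-3-carbonyl]-1,3-oxazolidin-2-one | O=C1C[C@@H](C(=O)N2[C@H](Cc3ccccc3)COC2=O)[C@H](C[C@]4(C)COC(C)(C)O4)O1 | intermediate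
13 | (2S,3R)-5-oxo-2-{[(4R)-2,2,4-trimethyl-1,3-dioxolan-4-yl]methyl}oxolane-3-carboperoxoic acid (as lithium salt) | O=C1C[C@@H](C(=O)OO)[C@H](C[C@]2(C)COC(C)(C)O2)O1 | intermediate
14 | (2S,3R)-5-oxo-2-{[(4R)-2,2,4-trimethyl-1,3-dioxolan-4-yl]methyl}oxolane-3-carboxylic acid | O=C1C[C@@H](C(=O)O)[C@H](C[C@]2(C)COC(C)(C)O2)O1 | intermediate
15 | ethynyltrimethylsilane | C#C[Si](C)(C)C | starting material
16 | (2S,3R)-5-oxo-2-{[(4R)-2,2,4-trimethyl-1,3-dioxolan-4-yl]methyl}oxolane-3-carbonyl chloride | O=C1C[C@@H](C(Cl)=O)[C@H](C[C@]2(C)COC(C)(C)O2)O1 | intermediate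
17 | (4R,5S)-4-[3-(trimethylsilyl)prop-2-ynoyl]-5-{[(4R)-2,2,4-trimethyl-1,3-dioxolan-4-yl]methyl}oxolan-2-one | O=C1C[C@@H](C(=O)C#C[Si](C)(C)C)[C@H](C[C@]2(C)COC(C)(C)O2)O1 | intermediate
18 | (4S,5S)-4-[(1S)-1-hydroxy-3-(trimethylsilyl)prop-2-yn-1-yl]-5-{[(4R)-2,2,4-trimethyl-1,3-dioxolan-4-yl]methyl}oxolan-2-one | O=C1C[C@@H]([C@H](O)C#C[Si](C)(C)C)[C@H](C[C@]2(C)COC(C)(C)O2)O1 | intermediate
19 | (4R,5S)-4-[(1S)-1-{[tert-butyl(dimethyl)silyl]oxy}-3-(trimethylsilyl)prop-2-yn-1-yl]-5-{[(4R)-2,2,4-trimethyl-1,3-dioxolan-4-yl]methyl}oxolan-2-one | O=C1C[C@@H]([C@H](O[Si](C)(C)C(C)(C)C)C#C[Si](C)(C)C)[C@H](C[C@]2(C)COC(C)(C)O2)O1 | intermediate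
20 | (4R,5S)-4-[(1S)-1-{[tert-butyl(dimethyl)silyl]oxy}prop-2-yn-1-yl]-5-{[(4R)-2,2,4-trimethyl-1,3-dioxolan-4-yl]methyl}oxolan-2-one | O=C1C[C@@H]([C@H](O[Si](C)(C)C(C)(C)C)C#C)[C@H](C[C@]2(C)COC(C)(C)O2)O1 | intermediate
21 | (4R,5S)-4-[(1R)-1-{[tert-butyl(dimethyl)silyl]oxy}prop-2-en-1-yl]-5-{[(4R)-2,2,4-trimethyl-1,3-dioxolan-4-yl]methyl}oxolan-2-one | O=C1C[C@@H]([C@H](O[Si](C)(C)C(C)(C)C)C=C)[C@H](C[C@]2(C)COC(C)(C)O2)O1 | intermediate
22 | N,N-dimethylmethaniminium iodide (Eschenmoser's salt) | C=[N+](C)C.[I-] | starting material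
23 | lithium enolate of 21 | [Li]OC1=C[C@@H]([C@H](O[Si](C)(C)C(C)(C)C)C=C)[C@H](C[C@]2(C)COC(C)(C)O2)O1 | intermediate
24 | (4R,5S)-4-[(1R)-1-{[tert-butyl(dimethyl)silyl]oxy}prop-2-en-1-yl]-3-[(dimethylamino)methyl]-5-{[(4R)-2,2,4-trimethyl-1,3-dioxolan-4-yl]methyl}oxolan-2-one (C3 epimers, mainly 3,4-trans) | O=C1C(CN(C)C)[C@@H]([C@H](O[Si](C)(C)C(C)(C)C)C=C)[C@H](C[C@]2(C)COC(C)(C)O2)O1 | intermediate
25 | N,N,N-trimethylammonium iodide of 24 | O=C1C(C[N+](C)(C)C)[C@@H]([C@H](O[Si](C)(C)C(C)(C)C)C=C)[C@H](C[C@]2(C)COC(C)(C)O2)O1.[I-] | intermediate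
26 | (4R,5S)-4-[(1R)-1-{[tert-butyl(dimethyl)silyl]oxy}prop-2-en-1-yl]-3-methylidene-5-{[(4R)-2,2,4-trimethyl-1,3-dioxolan-4-yl]methyl}oxolan-2-one | O=C1C(=C)[C@@H]([C@H](O[Si](C)(C)C(C)(C)C)C=C)[C@H](C[C@]2(C)COC(C)(C)O2)O1 | intermediate
27 | (4R,5S)-4-[(1R)-1-{[tert-butyl(dimethyl)silyl]oxy}prop-2-en-1-yl]-5-[(2R)-2,3-dihydroxy-2-methylpropyl]-3-methylideneoxolan-2-one | O=C1C(=C)[C@@H]([C@H](O[Si](C)(C)C(C)(C)C)C=C)[C@H](C[C@@](C)(O)CO)O1 | intermediate
28 | (2R)-3-[(2S,3R)-3-[(1R)-1-{[tert-butyl(dimethyl)silyl]oxy}prop-2-en-1-yl]-4-methylidene-5-oxooxolan-2-yl]-2-hydroxy-2-methylpropanal | O=C1C(=C)[C@@H]([C@H](O[Si](C)(C)C(C)(C)C)C=C)[C@H](C[C@@](C)(O)C=O)O1 | intermediate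
29 | 2-methylbut-1-en-3-yne | C=C(C)C#C | starting material
30 | lithium 3-methylbut-3-en-1-yn-1-ide | [Li]C#CC(C)=C | intermediate
31 | (4R,5S)-4-[(1R)-1-{[tert-butyl(dimethyl)silyl]oxy}prop-2-en-1-yl]-5-[(2R)-2,3-dihydroxy-2,6-dimethylhept-6-en-4-yn-1-yl]-3-methylideneoxolan-2-one (both epimers at the new carbinol) | O=C1C(=C)[C@@H]([C@H](O[Si](C)(C)C(C)(C)C)C=C)[C@H](C[C@@](C)(O)C(O)C#CC(C)=C)O1 | intermediate
32 | (4R,5S)-4-[(1R)-1-{[tert-butyl(dimethyl)silyl]oxy}prop-2-en-1-yl]-5-[(2R)-2-hydroxy-2,6-dimethyl-3-oxohept-6-en-4-yn-1-yl]-3-methylideneoxolan-2-one | O=C1C(=C)[C@@H]([C@H](O[Si](C)(C)C(C)(C)C)C=C)[C@H](C[C@@](C)(O)C(=O)C#CC(C)=C)O1 | intermediate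
33 | (4R,5S)-4-[(1R)-1-{[tert-butyl(dimethyl)silyl]oxy}prop-2-en-1-yl]-3-methylidene-5-{[(2R)-2-methyl-3-oxo-5-(prop-1-en-2-yl)-2,3-dihydrofuran-2-yl]methyl}oxolan-2-one | O=C1C(=C)[C@@H]([C@H](O[Si](C)(C)C(C)(C)C)C=C)[C@H](C[C@@]2(C)OC(C(C)=C)=CC2=O)O1 | intermediate
34 | (4Z,6R,7R,8S,10R)-6-{[tert-butyl(dimethyl)silyl]oxy}-3,10-epoxy-1-oxogermacra-2,4,11(13)-trien-12,8-olide | C=C1C(=O)O[C@H]2C[C@@]3(C)OC(=CC3=O)/C(C)=C\[C@@H](O[Si](C)(C)C(C)(C)C)[C@H]12 | intermediate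
35 | (4Z,6R,7S,8S,10R)-6-hydroxy-3,10-epoxy-1-oxogermacra-2,4,11(13)-trien-12,8-olide | C=C1C(=O)O[C@H]2C[C@@]3(C)OC(=CC3=O)/C(C)=C\[C@@H](O)[C@H]12 | intermediate
36 | [(2R)-2-methyloxiran-2-yl]methanol ((R)-2-methylglycidol) | OC[C@]1(C)CO1 | starting material
37 | (2S)-2-methyloxirane-2-carboxylic acid | OC(=O)[C@]1(C)CO1 | intermediate
38 | (2S)-2-methyloxirane-2-carboxylic 2,4,6-trichlorobenzoic anhydride | O=C(OC(=O)c1c(Cl)cc(Cl)cc1Cl)[C@]2(C)CO2 | intermediate
39 | (4Z,6R,7R,8S,10R)-3,10-epoxy-1-oxo-12,8-olidogermacra-2,4,11(13)-trien-6-yl (2S)-2-methyloxirane-2-carboxylate (CNP0321429.1) | C=C1C(=O)O[C@H]2C[C@@]3(C)OC(=CC3=O)/C(C)=C\[C@@H](OC(=O)[C@]3(C)CO3)[C@H]12 | target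

**Totals**
Total step count: 22. Longest linear sequence: 20 steps (1–3, 5–20, 22); steps 4 and 21 are side branches.

**Steps most likely to fail, with fallbacks**

Step 7. The acid chloride has an α-stereocentre and a β-acyloxy group, so Et3N could cause ketene formation, C7 epimerisation or E1cB opening of the lactone. The fallback sets out from 14 and returns at 17, replacing acylation by carbonyl addition and oxidation. Chemoselective reduction of the acid with BH3·SMe2 (THF, 0 °C) gives the hydroxymethyl lactone F1. Dess–Martin oxidation gives the lactone aldehyde F2. Addition of LiC≡CSiMe3 (THF, −78 °C, cold AcOH quench) gives the epimeric propargylic alcohols F3. Dess–Martin oxidation converges both epimers on ynone 17, and step 8 then sets C6 as before.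

Step 16. A lithium acetylide is used beside a free tertiary hydroxyl, a lactone and a Michael-accepting methylene lactone. The fallback sets out from 28 and 29 and returns at 31, replacing the basic organolithium by a chromium-mediated Nozaki–Hiyama–Kishi alkynylation. Enyne 29 is iodinated (N-iodosuccinimide, AgNO3 cat., acetone) to the iodoalkyne 4-iodo-2-methylbut-1-en-3-yne F4. F4 is coupled with 28 using CrCl2 and NiCl2 (cat.) in THF at 25 °C; the alkynylchromium species is non-basic and adds only to the aldehyde, giving 31.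

Step 19. The ring is strained and bicyclic, the new olefin is trisubstituted, and the allylic silyl ether is bulky. The fallback sets out from 33 and returns at 39, changing the order of events so that the metathesis substrate carries the smaller, final acyloxy group (bypassing 34 and 35). HF·pyridine on 33 gives the acyclic allylic alcohol F5. Yamaguchi esterification of F5 with 37 (through 38) gives the acyclic epoxy ester F6. Ring-closing metathesis of F6 (second-generation Hoveyda–Grubbs catalyst, toluene, 1 mM, 100 °C) then gives 39 directly.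

**Further compounds**
F1 | step 7 | (4S,5S)-4-(hydroxymethyl)-5-{[(4R)-2,2,4-trimethyl-1,3-dioxolan-4-yl]methyl}oxolan-2-one | O=C1C[C@@H](CO)[C@H](C[C@]2(C)COC(C)(C)O2)O1
F2 | step 7 | (2S,3R)-5-oxo-2-{[(4R)-2,2,4-trimethyl-1,3-dioxolan-4-yl]methyl}oxolane-3-carbaldehyde | O=C1C[C@@H](C=O)[C@H](C[C@]2(C)COC(C)(C)O2)O1
F3 | step 7 | 4-[1-hydroxy-3-(trimethylsilyl)prop-2-yn-1-yl]-5-{[(4R)-2,2,4-trimethyl-1,3-dioxolan-4-yl]methyl}oxolan-2-one, ring centres as in 18, both carbinol epimers | O=C1C[C@@H](C(O)C#C[Si](C)(C)C)[C@H](C[C@]2(C)COC(C)(C)O2)O1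
F4 | step 16 | 4-iodo-2-methylbut-1-en-3-yne | C=C(C)C#CI
F5 | step 19 | (4S,5S)-4-[(1R)-1-hydroxyprop-2-en-1-yl]-3-methylidene-5-{[(2R)-2-methyl-3-oxo-5-(prop-1-en-2-yl)-2,3-dihydrofuran-2-yl]methyl}oxolan-2-one | O=C1C(=C)[C@@H]([C@H](O)C=C)[C@H](C[C@@]2(C)OC(C(C)=C)=CC2=O)O1
F6 | step 19 | (1R)-1-[(2S,3R)-4-methylidene-2-{[(2R)-2-methyl-3-oxo-5-(prop-1-en-2-yl)-2,3-dihydrofuran-2-yl]methyl}-5-oxooxolan-3-yl]prop-2-en-1-yl (2S)-2-methyloxirane-2-carboxylate | O=C1C(=C)[C@@H]([C@H](OC(=O)[C@]3(C)CO3)C=C)[C@H](C[C@@]2(C)OC(C(C)=C)=CC2=O)O1
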